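Stir a closed vessel of starting complex and incoming ligand at constant volume and temperature, and follow what the starting complex turns into.

all flasks: starting complex 0.10 M

|  | incoming ligand | remark | time |
|---|---|---|---|
| ash | 0.22 M | run made earlier |  |
| oak | 0.26 M | run made earlier |  |
| amber | 0.200 M |  | 25 d |
| ochre | 0.300 M |  | 25 d |

| run | time / d | complex with three exchanged / % | complex with two exchanged / % | starting complex / % |
|---|---|---|---|---|
| ash | 1.04 | 1 | 7 | 32 |
| ash | 3.00 | 3 | 26 | 5 |
| ash | 6.00 | 3 | 34 | 4 |
| ash | 8.00 | 4 | 39 | 0 |
| ash | 12.0 | 4 | 37 | 3 |
| oak | 2.50 | 0 | 24 | 8 |
| oak | 5.00 | 3 | 36 | 2 |
| oak | 8.00 | 6 | 40 | 0 |
| oak | 10.0 | 4 | 40 | 0 |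
| oak | 12.0 | 3 | 40 | 0 |

(standard deviation of a reading: 1.5 percentage points)

- percentages count the starting complex that a species holds: one self-condensation product counts as two
- reactions considered so far: starting complex + incoming ligand <-> leaving ligand + complex with one exchanged; complex with one exchanged + incoming ligand <-> leaving ligand + complex with two exchanged; complex with two exchanged + incoming ligand <-> leaving ligand + complex with three exchanged; complex with three exchanged + incoming ligand <-> leaving ligand + complex with four exchanged; leaving ligand -> by-product carried off; 2 starting complex -> self-condensation product

* which of these holds the largest part of the starting complex at the end of amber (complex with two exchanged / complex with one exchanged / complex with three exchanged / complex with four exchanged / starting complex)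
* which of these holds the largest part of the starting complex at the end of ochre (complex with two exchanged / complex with one exchanged / complex with three exchanged / complex with four exchanged / starting complex)
* how much complex with three exchanged is there at the end of amber, in percent of the starting complex charged

Set the zero of the scale first. If all sites were alike, forward exchange would run in proportion to the sites left: two on complex with two exchanged, one on complex with three exchanged. In a steady forward passage each step takes one incoming ligand, so the ligand cancels, and complex with three exchanged would stand to complex with two exchanged at a ratio of 2.

Now read the late rows, from 6.00 d in ash and from 5.00 d in oak, complex with three exchanged against complex with two exchanged. Ash gives 0.100 and oak gives 0.103, about the same although oak was charged with more ligand. One reading carries 1.5 percentage points, so pool these rows. This gives the passage ratio, late complex with three exchanged over late complex with two exchanged, as a reading of 0.102.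

It lies far below the zero, so in ash and oak take complex with three exchanged as a transit species and complex with two exchanged as the resting state. I expect what leaves complex with two exchanged in these flasks to pass on to complex with four exchanged.

Ash, charged closer to amber than oak, reads a late mean of 36.7 % of complex with two exchanged. Take that reading for the end of amber and multiply, and my estimate for amber is 3.72 % of complex with three exchanged. I put complex with two exchanged first in amber and leave ochre open between it and complex with four exchanged.

The forecast differs in its ground, holding that “exchange effectively stalls there”, and names complex with two exchanged for amber, complex with two exchanged for ochre and 4 % for the amount.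

Among the forms asked, amber ends led by complex with two exchanged, with 3.01 % of complex with three exchanged. Among the same forms, ochre ends led by complex with four exchanged, at 45.7 % against 23.3 % of complex with two exchanged.

    starting complex + incoming ligand ⇌ leaving ligand + complex with one exchanged (K = 1.24, k = 4.07 × 10⁻⁵ M⁻¹ s⁻¹)
    complex with one exchanged + incoming ligand ⇌ leaving ligand + complex with two exchanged (K = 0.700, k = 2.29 × 10⁻⁵ M⁻¹ s⁻¹)
    complex with two exchanged + incoming ligand ⇌ leaving ligand + complex with three exchanged (K = 108, k = 6.29 × 10⁻⁶ M⁻¹ s⁻¹)
    complex with three exchanged + incoming ligand ⇌ leaving ligand + complex with four exchanged (K = 0.750, k = 7.70 × 10⁻⁵ M⁻¹ s⁻¹)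
    leaving ligand → by-product carried off (k = 7.40 × 10⁻⁵ s⁻¹)
    2 starting complex → self-condensation product (k = 4.61 × 10⁻⁵ M⁻¹ s⁻¹)

Amber's complex with two exchanged stands at 33.2 %, lower than the ash mean, and the passage ratio turns that into 3.37 % of complex with three exchanged, where amber holds 3.01 %. Take the neighbour of amber charged with 0.040 M of starting complex, which makes its incoming ligand 5.00 equiv. At 25.0 d this neighbour holds 24.9 % of complex with two exchanged, so the ratio gives 2.52 % of complex with three exchanged, and the neighbour holds 2.33 %.

Readings and results are calculated for an exercise; the scatter is artificial.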